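## Retrosynthetic overview

1. The target is read as epicatechin-(4β→8)-epifisetinidol-(4β→8)-catechin (upper unit 2R,3R; middle unit 5-deoxy, 2R,3R; lower unit 2R,3S). The final disconnection opens ring C of the lower catechin unit (O1, C2, C3, C4, C4a, C8a) by a [4+2] cycloaddition of an ortho-quinone methide (C4=C4a–C8a=O1) with the (E)-2-arylvinyl acetate 29, which delivers C2, C3, the C3 oxygen and ring B and sets both stereocentres.
2. Enabling feature: ring A of the lower unit is a phloroglucinol, so C4 is a benzylic CH2 ortho to O1 and ortho/para to O5 and O7 and the quinone methide forms under mild acid. C2 is benzylic to the catechol ring B and C3 carries oxygen, so C2–C3 maps onto an (E)-β-acyloxystyrene polarised by its aryl group.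
3. The quinone methide precursor 26 comes from ortho-formylation and reduction of a phenol made by Friedel–Crafts capture of the middle-unit C4 cation (from 14) by 3,5-bis(benzyloxy)phenol. The upper interflavan bond follows by coupling the bromine-capped epicatechin cation (from 24) at C8, the only free position ortho to a free phenol in 19.
4. Ring order: the upper rings come from (−)-epicatechin; the middle ring C is closed by Shi epoxidation and 6-endo phenol opening (step 6), followed by C3 inversion through oxidation/reduction; the lower ring C is closed last (step 23).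
5. End game: methanolysis of two acetates, then one hydrogenolysis that removes eleven benzyl ethers and four aryl bromides.

Key step: step 23

## Route

Step 1
Reactants: 1 2′,4′-dihydroxyacetophenone
Product: 2 1-[4-(allyloxy)-2-hydroxyphenyl]ethan-1-one
Conditions: allyl bromide (1.05 equiv), K2CO3, acetone, reflux
Reagents that add atoms: allyl bromide, C=CCBr
Why: Williamson etherification; the 2′-OH is hydrogen-bonded to the ketone, so only the 4′-OH should be alkylated.

Step 2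
Reactants: 2 1-[4-(allyloxy)-2-hydroxyphenyl]ethan-1-one; 3 3,4-bis(benzyloxy)benzaldehyde
Product: 4 (E)-1-[4-(allyloxy)-2-hydroxyphenyl]-3-[3,4-bis(benzyloxy)phenyl]prop-2-en-1-one
Conditions: KOH, EtOH, rt
Reagents that add atoms: none
Why: Claisen–Schmidt aldol condensation should give the E-enone under thermodynamic control.

Step 3
Reactants: 4 (E)-1-[4-(allyloxy)-2-hydroxyphenyl]-3-[3,4-bis(benzyloxy)phenyl]prop-2-en-1-one
Product: 6 (E)-5-(allyloxy)-2-[3-(3,4-bis(benzyloxy)phenyl)prop-2-en-1-yl]phenol, via aryl ethyl carbonate 5 (not isolated)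
Conditions: ClCO2Et, Et3N, THF, 0 °C; then NaBH4, THF–H2O, 0 °C → rt
Reagents that add atoms: none
Why: Known reductive deoxygenation of 2′-hydroxychalcones: 1,2-reduction, carbonate transfer and loss of ethyl carbonate give a quinone methide that a second hydride reduces at the benzylic carbon, leaving the E-styrene intact.

Step 4
Reactants: 6 (E)-5-(allyloxy)-2-[3-(3,4-bis(benzyloxy)phenyl)prop-2-en-1-yl]phenol
Product: 7 tert-butyldimethylsilyl ether of 6
Conditions: TBSCl, imidazole, DMF, rt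
Reagents that add atoms: tert-butyldimethylsilyl chloride, CC(C)(C)[Si](C)(C)Cl
Why: Silylation protects the phenol from the oxidant of the next step.

Step 5
Reactants: 7 tert-butyldimethylsilyl ether of 6
Product: 8 (2S,3S)-2-[3,4-bis(benzyloxy)phenyl]-3-[4-(allyloxy)-2-(tert-butyldimethylsilyloxy)benzyl]oxirane
Conditions: L-fructose-derived Shi ketone (1,2:4,5-di-O-isopropylidene-β-L-erythro-2,3-hexodiulo-2,6-pyranose, 0.3 equiv), KHSO5 (Oxone), K2CO3, Bu4NHSO4, aq. Na2B4O7 buffer, MeCN–dimethoxymethane, 0 °C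
Reagents that add atoms: potassium peroxymonosulfate, [K+].[O-]S(=O)(=O)OO
Why: Shi asymmetric epoxidation; the dioxirane of the L-fructose-derived ketone should give the (S,S)-epoxide of the trans-styrene (the D-fructose ketone gives R,R), and the monosubstituted allyl ether should react far more slowly.

Step 6
Reactants: 8 (2S,3S)-2-[3,4-bis(benzyloxy)phenyl]-3-[4-(allyloxy)-2-(tert-butyldimethylsilyloxy)benzyl]oxirane
Product: 10 (2R,3S)-7-(allyloxy)-2-[3,4-bis(benzyloxy)phenyl]chroman-3-ol (2,3-trans), via phenol epoxide 9 (not isolated)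
Conditions: TBAF, AcOH, THF, 0 °C; then CSA (10 mol %), CH2Cl2, −20 °C
Reagents that add atoms: none
Why: Desilylation, then acid-catalysed 6-endo epoxide opening: the phenol should attack the benzylic carbon (activated by the 4-alkoxyphenyl group) with inversion while C3 keeps its oxygen, giving the 2,3-trans (2R,3S) flavan-3-ol.

Step 7
Reactants: 10 (2R,3S)-7-(allyloxy)-2-[3,4-bis(benzyloxy)phenyl]chroman-3-ol
Product: 11 (2R)-7-(allyloxy)-2-[3,4-bis(benzyloxy)phenyl]chroman-3-one
Conditions: Dess–Martin periodinane, CH2Cl2, 0 °C → rt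
Reagents that add atoms: none
Why: Dess–Martin oxidation is neutral enough to leave the C2 centre next to the new ketone unepimerised.

Step 8
Reactants: 11 (2R)-7-(allyloxy)-2-[3,4-bis(benzyloxy)phenyl]chroman-3-one
Product: 12 (2R,3R)-7-(allyloxy)-2-[3,4-bis(benzyloxy)phenyl]chroman-3-ol (2,3-cis, epifisetinidol series)
Conditions: LiBH(s-Bu)3, THF, −78 °C; aq. work-up
Reagents that add atoms: none
Why: Diastereoselective ketone reduction; the bulky hydride should add anti to the C2 aryl group, so the C3 hydroxyl ends up cis to it, as in the known catechin-to-epicatechin oxidation/reduction.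

Step 9
Reactants: 12 (2R,3R)-7-(allyloxy)-2-[3,4-bis(benzyloxy)phenyl]chroman-3-ol
Product: 13 (2R,3R)-7-(allyloxy)-3-(benzyloxy)-2-[3,4-bis(benzyloxy)phenyl]chromane
Conditions: NaH, BnBr, Bu4NI (cat.), DMF, 0 °C → rt
Reagents that add atoms: benzyl bromide, BrCc1ccccc1
Why: Williamson benzylation gives a C3 ether that survives all later steps and leaves in the final hydrogenolysis.

Step 10
Reactants: 13 (2R,3R)-7-(allyloxy)-3-(benzyloxy)-2-[3,4-bis(benzyloxy)phenyl]chromane
Product: 14 the 4β-(2-ethoxyethoxy) derivative of 13 (2,3-cis, 3,4-trans)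
Conditions: DDQ (2 equiv), 2-ethoxyethanol, CH2Cl2, rt
Reagents that add atoms: 2-ethoxyethanol, CCOCCO
Why: DDQ benzylic oxidation; hydride abstraction at C4 (para to O7, ortho to O1) and capture of the cation by the alcohol anti to the C2 aryl and C3 benzyloxy groups should give the 4β-ether, whose configuration is lost again on ionisation.

Step 11
Reactants: 14 the 4β-(2-ethoxyethoxy) derivative of 13; 15 3,5-bis(benzyloxy)phenol
Product: 16 2-[(2R,3R)-7-(allyloxy)-3-(benzyloxy)-2-(3,4-bis(benzyloxy)phenyl)chroman-4β-yl]-3,5-bis(benzyloxy)phenol (3,4-trans)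
Conditions: 15 (4 equiv), TMSOTf (0.5 equiv), CH2Cl2, −78 → −40 °C
Reagents that add atoms: none
Why: Lewis-acid-mediated Friedel–Crafts interflavan coupling; the C4 cation should be captured by the excess phenol at the carbon flanked by OH and OBn (less hindered than the one between two OBn groups) and from the β-face anti to the 2-aryl and 3-benzyloxy groups, which sets C4 as 3,4-trans.

Step 12
Reactants: 16 2-[(2R,3R)-7-(allyloxy)-3-(benzyloxy)-2-(3,4-bis(benzyloxy)phenyl)chroman-4β-yl]-3,5-bis(benzyloxy)phenol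
Product: 17 4,6-bis(benzyloxy)-2-hydroxy-3-[(2R,3R)-7-(allyloxy)-3-(benzyloxy)-2-(3,4-bis(benzyloxy)phenyl)chroman-4β-yl]benzaldehyde
Conditions: MgCl2, Et3N, paraformaldehyde, THF, reflux
Reagents that add atoms: formaldehyde (as paraformaldehyde), C=O
Why: Magnesium-mediated ortho-formylation (Casnati–Skattebøl); the magnesium phenoxide delivers formaldehyde only to the free position ortho to the single free phenol, and a second formaldehyde oxidises the benzylic alkoxide to the aldehyde.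

Step 13
Reactants: 17 4,6-bis(benzyloxy)-2-hydroxy-3-[(2R,3R)-7-(allyloxy)-3-(benzyloxy)-2-(3,4-bis(benzyloxy)phenyl)chroman-4β-yl]benzaldehyde
Product: 18 the dibromide of 17 (Br at C5 of the benzaldehyde ring and at C6 of the chroman)
Conditions: NBS (2.05 equiv), CH2Cl2, −40 → 0 °C
Reagents that add atoms: N-bromosuccinimide, O=C1CCC(=O)N1Br
Why: Electrophilic aromatic bromination should take the two most activated free positions (para to the phenol on the phloroglucinol ring; C6, para to O1, on the chroman) and leave C8 between the two oxygens untouched.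

Step 14
Reactants: 18 the dibromide of 17
Product: 19 the 7-hydroxychroman obtained from 18 by loss of the allyl group
Conditions: Pd(PPh3)4 (5 mol %), K2CO3, MeOH–THF, rt
Reagents that add atoms: none
Why: Tsuji–Trost deallylation; zerovalent palladium ionises the aryl allyl ether and methoxide takes the allyl group, while the electron-rich hindered aryl bromides should not undergo oxidative addition at room temperature.

Step 15
Reactants: 20 (−)-epicatechin
Product: 21 5,7,3′,4′-tetra-O-benzyl-(−)-epicatechin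
Conditions: BnBr (4.4 equiv), K2CO3, DMF, 0 °C → rt
Reagents that add atoms: benzyl bromide, BrCc1ccccc1
Why: Williamson etherification of the four phenols; the secondary C3 alcohol is not deprotonated by carbonate.

Step 16
Reactants: 21 5,7,3′,4′-tetra-O-benzyl-(−)-epicatechin
Product: 22 3-O-acetyl-5,7,3′,4′-tetra-O-benzyl-(−)-epicatechin
Conditions: Ac2O, pyridine, DMAP (cat.), rt
Reagents that add atoms: acetic anhydride, CC(=O)OC(C)=O
Why: Acylation installs the participating C3 ester that later directs the 4β coupling.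

Step 17
Reactants: 22 3-O-acetyl-5,7,3′,4′-tetra-O-benzyl-(−)-epicatechin
Product: 23 the 4β-(2-ethoxyethoxy) derivative of 22
Conditions: DDQ (2 equiv), 2-ethoxyethanol, CH2Cl2, rt
Reagents that add atoms: 2-ethoxyethanol, CCOCCO
Why: DDQ C4 oxidation of a benzylated flavan-3-ol, a known reaction of this class; the alcohol adds trans to the C3 acetate.

Step 18
Reactants: 23 the 4β-(2-ethoxyethoxy) derivative of 22
Product: 24 the 6,8-dibromo derivative of 23
Conditions: NBS (2.2 equiv), CH2Cl2, −20 → 0 °C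
Reagents that add atoms: N-bromosuccinimide, O=C1CCC(=O)N1Br
Why: Electrophilic bromination of both free positions of ring A caps the electrophile so that its cation cannot self-condense; the bromines leave in the last step.

Step 19
Reactants: 19 the 7-hydroxychroman obtained from 18; 24 the 6,8-dibromo derivative of 23
Product: 25 3-O-acetyl-5,7,3′,4′-tetra-O-benzyl-6,8-dibromoepicatechin-(4β→8)-[3,3′,4′-tri-O-benzyl-6-bromoepifisetinidol] bearing at its C4 (β) a 2,4-bis(benzyloxy)-3-bromo-5-formyl-6-hydroxyphenyl group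
Conditions: 24 (1.8 equiv), BF3·OEt2 (2 equiv), 4 Å MS, CH2Cl2, −78 → −20 °C
Reagents that add atoms: none
Why: Lewis-acid-mediated Friedel–Crafts interflavan coupling with a bromine-capped electrophile; the acetoxonium-stabilised C4 cation can form a C–C bond only at C8 of 19, the single free aromatic position ortho to a free phenol (O-alkylation is reversible), and attack anti to the participating 3-acetoxy group should give the 4β (3,4-trans) linkage.

Step 20
Reactants: 25 the aldehyde from step 19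
Product: 26 the 2-hydroxybenzyl alcohol corresponding to 25 (5-hydroxymethyl in place of 5-formyl)
Conditions: NaBH4, THF–MeOH, −10 °C; pH 7 work-up
Reagents that add atoms: none
Why: Borohydride reduction of the aryl aldehyde; the acetate, aryl bromides and benzyl ethers should be untouched.

Step 21
Reactants: 3 3,4-bis(benzyloxy)benzaldehyde
Product: 28 potassium (E)-[2-(3,4-bis(benzyloxy)phenyl)ethenyl]trifluoroborate, via pinacol alkenylboronate 27 (not isolated)
Conditions: CH2(Bpin)2, LiTMP (lithium 2,2,6,6-tetramethylpiperidide), THF, −78 °C → rt; then KHF2, MeOH–H2O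
Reagents that add atoms: bis[(pinacolato)boryl]methane, CC1(C)OB(CB2OC(C)(C)C(C)(C)O2)OC1(C)C; potassium hydrogen difluoride, [K+].[F-].F
Why: Boron–Wittig olefination of an aryl aldehyde should give the E-alkenylboronate, which KHF2 converts into the crystalline trifluoroborate.

Step 22
Reactants: 28 potassium (E)-[2-(3,4-bis(benzyloxy)phenyl)ethenyl]trifluoroborate
Product: 29 (E)-2-[3,4-bis(benzyloxy)phenyl]ethenyl acetate
Conditions: AcOH, CuBr (10 mol %), DMAP, 4 Å MS, O2 (1 atm), MeCN, 50 °C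
Reagents that add atoms: acetic acid, CC(=O)O
Why: Copper-catalysed oxidative coupling of an alkenyltrifluoroborate with a carboxylic acid (Chan–Lam type) should replace boron by acetoxy with retention of the E geometry.

Step 23
Reactants: 26 the 2-hydroxybenzyl alcohol corresponding to 25; 29 (E)-2-[3,4-bis(benzyloxy)phenyl]ethenyl acetate
Product: 31 3-O-acetyl-5,7,3′,4′-tetra-O-benzyl-6,8-dibromoepicatechin-(4β→8)-[3,3′,4′-tri-O-benzyl-6-bromoepifisetinidol]-(4β→8)-[3-O-acetyl-5,7,3′,4′-tetra-O-benzyl-6-bromocatechin], via ortho-quinone methide 30 (not isolated)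
Conditions: 29 (3 equiv), TRIP [3,3′-bis(2,4,6-triisopropylphenyl)-1,1′-binaphthyl-2,2′-diyl hydrogen phosphate, 10 mol %; enantiomer chosen for the configuration of 31], 5 Å MS, CH2Cl2, −30 → 0 °C
Reagents that add atoms: none
Why: Proposed new method: the chiral phosphoric acid ionises the 2,4,6-trioxygenated ortho-hydroxybenzyl alcohol of 26 to the ortho-quinone methide 30 (C4=C4a–C8a=O1, held as a hydrogen-bonded ion pair with the phosphate); its methylene C4 is attacked by the acetoxy-bearing carbon of 29 while O1 closes onto the benzylic carbon, an inverse-electron-demand oxa-[4+2] cycloaddition that forms C4–C3 and O1–C2 in one operation. The closest known reaction type is the Brønsted-acid-catalysed [4+2] cycloaddition of in situ generated ortho-quinone methides with styrenes (flavan synthesis), extended here to a β-acyloxystyrene and to a methylene quinone methide under chiral-anion control. The pyran ring closes as a six-membered [4+2] adduct, suprafacial on the dienophile, or in the stepwise limit by 6-endo capture of the C2 benzylic cation by O1. The trans C2/C3 relationship follows from the E geometry of 29 and, if the reaction is stepwise, from the C3 acetoxy group, which bridges the C2 cation as the more stable trans-dioxolanylium ion that O1 opens with inversion; the (2R,3S) facial sense is imposed by the chiral phosphate (the acid enantiomer that gives it is found by trial), and because 26 is a single enantiomer the other facial isomer is a diastereomer removable by chromatography. The required regiochemistry (aryl on C2, oxygen on C3) is secured by the 3,4-bis(benzyloxy)phenyl group, which stabilises positive charge at C2 much better than the ester oxygen can at C3. Chemoselectivity is secured by the substrate: the only ortho-hydroxybenzyl alcohol sits on the phloroglucinol ring, every other nucleophilic ring A position is blocked by bromine or carbon so the quinone methide cannot self-condense, and the weak acid should leave both interflavan bonds intact.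

Step 24
Reactants: 31 the bis-acetate from step 23
Product: 32 5,7,3′,4′-tetra-O-benzyl-6,8-dibromoepicatechin-(4β→8)-[3,3′,4′-tri-O-benzyl-6-bromoepifisetinidol]-(4β→8)-[5,7,3′,4′-tetra-O-benzyl-6-bromocatechin]
Conditions: K2CO3, MeOH–THF, rt
Reagents that add atoms: none
Why: Base-catalysed transesterification removes both C3 acetates before the base-sensitive free polyphenol is released.

Step 25
Reactants: 32 the diol from step 24
Product: 33 epicatechin-(4β→8)-epifisetinidol-(4β→8)-catechin (CNP0270097.1)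
Conditions: H2 (1 atm), Pd(OH)2/C, Et3N (5 equiv), THF–MeOH–H2O, rt
Reagents that add atoms: none
Why: Catalytic hydrogenolysis cleaves the eleven benzyl ethers and the four aryl C–Br bonds, with Et3N buffering the HBr so that the acid-labile interflavan bonds survive; no stereocentre is touched.

## Compound list

1 | 2′,4′-dihydroxyacetophenone | CC(=O)c1ccc(O)cc1O | starting material
2 | 1-[4-(allyloxy)-2-hydroxyphenyl]ethan-1-one | CC(=O)c1ccc(OCC=C)cc1O | intermediate
3 | 3,4-bis(benzyloxy)benzaldehyde | O=Cc1ccc(OCc2ccccc2)c(OCc2ccccc2)c1 | starting material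
4 | (E)-1-[4-(allyloxy)-2-hydroxyphenyl]-3-[3,4-bis(benzyloxy)phenyl]prop-2-en-1-one | O=C(/C=C/c1ccc(OCc2ccccc2)c(OCc2ccccc2)c1)c1ccc(OCC=C)cc1O | intermediate
5 | 5-(allyloxy)-2-[(E)-3-(3,4-bis(benzyloxy)phenyl)acryloyl]phenyl ethyl carbonate | CCOC(=O)Oc1cc(OCC=C)ccc1C(=O)/C=C/c1ccc(OCc2ccccc2)c(OCc2ccccc2)c1 | intermediate
6 | (E)-5-(allyloxy)-2-[3-(3,4-bis(benzyloxy)phenyl)prop-2-en-1-yl]phenol | Oc1cc(OCC=C)ccc1C/C=C/c1ccc(OCc2ccccc2)c(OCc2ccccc2)c1 | intermediate
7 | tert-butyldimethylsilyl ether of 6 | CC(C)(C)[Si](C)(C)Oc1cc(OCC=C)ccc1C/C=C/c1ccc(OCc2ccccc2)c(OCc2ccccc2)c1 | intermediate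
8 | (2S,3S)-2-[3,4-bis(benzyloxy)phenyl]-3-[4-(allyloxy)-2-(tert-butyldimethylsilyloxy)benzyl]oxirane | C=CCOc1ccc(C[C@@H]2O[C@H]2c2ccc(OCc3ccccc3)c(OCc3ccccc3)c2)c(O[Si](C)(C)C(C)(C)C)c1 | intermediate
9 | 5-(allyloxy)-2-{[(2S,3S)-3-(3,4-bis(benzyloxy)phenyl)oxiran-2-yl]methyl}phenol | C=CCOc1ccc(C[C@@H]2O[C@H]2c2ccc(OCc3ccccc3)c(OCc3ccccc3)c2)c(O)c1 | intermediate
10 | (2R,3S)-7-(allyloxy)-2-[3,4-bis(benzyloxy)phenyl]chroman-3-ol (2,3-trans) | C=CCOc1ccc2c(c1)O[C@H](c1ccc(OCc3ccccc3)c(OCc3ccccc3)c1)[C@@H](O)C2 | intermediate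
11 | (2R)-7-(allyloxy)-2-[3,4-bis(benzyloxy)phenyl]chroman-3-one | C=CCOc1ccc2c(c1)O[C@H](c1ccc(OCc3ccccc3)c(OCc3ccccc3)c1)C(=O)C2 | intermediate
12 | (2R,3R)-7-(allyloxy)-2-[3,4-bis(benzyloxy)phenyl]chroman-3-ol (2,3-cis) | C=CCOc1ccc2c(c1)O[C@H](c1ccc(OCc3ccccc3)c(OCc3ccccc3)c1)[C@H](O)C2 | intermediate
13 | (2R,3R)-7-(allyloxy)-3-(benzyloxy)-2-[3,4-bis(benzyloxy)phenyl]chromane | C=CCOc1ccc2c(c1)O[C@H](c1ccc(OCc3ccccc3)c(OCc3ccccc3)c1)[C@H](OCc1ccccc1)C2 | intermediate
14 | 4β-(2-ethoxyethoxy) derivative of 13 (2,3-cis, 3,4-trans) | C=CCOc1ccc2c(c1)O[C@H](c1ccc(OCc3ccccc3)c(OCc3ccccc3)c1)[C@H](OCc1ccccc1)[C@H]2OCCOCC | intermediate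
15 | 3,5-bis(benzyloxy)phenol | Oc1cc(OCc2ccccc2)cc(OCc2ccccc2)c1 | starting material
16 | 2-[(2R,3R)-7-(allyloxy)-3-(benzyloxy)-2-(3,4-bis(benzyloxy)phenyl)chroman-4β-yl]-3,5-bis(benzyloxy)phenol | C=CCOc1ccc2c(c1)O[C@H](c1ccc(OCc3ccccc3)c(OCc3ccccc3)c1)[C@H](OCc1ccccc1)[C@H]2c1c(OCc2ccccc2)cc(OCc2ccccc2)cc1O | intermediate
17 | 4,6-bis(benzyloxy)-2-hydroxy-3-[(2R,3R)-7-(allyloxy)-3-(benzyloxy)-2-(3,4-bis(benzyloxy)phenyl)chroman-4β-yl]benzaldehyde | C=CCOc1ccc2c(c1)O[C@H](c1ccc(OCc3ccccc3)c(OCc3ccccc3)c1)[C@H](OCc1ccccc1)[C@H]2c1c(OCc2ccccc2)cc(OCc2ccccc2)c(C=O)c1O | intermediate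
18 | dibromide of 17 (5-bromo on the benzaldehyde ring, 6-bromo on the chroman) | C=CCOc1c(Br)cc2c(c1)O[C@H](c1ccc(OCc3ccccc3)c(OCc3ccccc3)c1)[C@H](OCc1ccccc1)[C@H]2c1c(OCc2ccccc2)c(Br)c(OCc2ccccc2)c(C=O)c1O | intermediate
19 | 7-hydroxychroman from 18 (allyl removed) | Oc1c(Br)cc2c(c1)O[C@H](c1ccc(OCc3ccccc3)c(OCc3ccccc3)c1)[C@H](OCc1ccccc1)[C@H]2c1c(OCc2ccccc2)c(Br)c(OCc2ccccc2)c(C=O)c1O | intermediate
20 | (−)-epicatechin, (2R,3R) | Oc1cc(O)c2c(c1)O[C@H](c1ccc(O)c(O)c1)[C@H](O)C2 | starting material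
21 | 5,7,3′,4′-tetra-O-benzyl-(−)-epicatechin | c1ccccc1COc1cc(OCc3ccccc3)c2c(c1)O[C@H](c1ccc(OCc3ccccc3)c(OCc3ccccc3)c1)[C@H](O)C2 | intermediate
22 | 3-O-acetyl-5,7,3′,4′-tetra-O-benzyl-(−)-epicatechin | c1ccccc1COc1cc(OCc3ccccc3)c2c(c1)O[C@H](c1ccc(OCc3ccccc3)c(OCc3ccccc3)c1)[C@H](OC(C)=O)C2 | intermediate
23 | 4β-(2-ethoxyethoxy) derivative of 22 | c1ccccc1COc1cc(OCc3ccccc3)c2c(c1)O[C@H](c1ccc(OCc3ccccc3)c(OCc3ccccc3)c1)[C@H](OC(C)=O)[C@H]2OCCOCC | intermediate
24 | 6,8-dibromo derivative of 23 | c1ccccc1COc1c(Br)c(OCc3ccccc3)c2c(c1Br)O[C@H](c1ccc(OCc3ccccc3)c(OCc3ccccc3)c1)[C@H](OC(C)=O)[C@H]2OCCOCC | intermediate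
25 | 3-O-acetyl-5,7,3′,4′-tetra-O-benzyl-6,8-dibromoepicatechin-(4β→8)-[3,3′,4′-tri-O-benzyl-6-bromoepifisetinidol] with a 2,4-bis(benzyloxy)-3-bromo-5-formyl-6-hydroxyphenyl group at C4 (β) | c1ccccc1COc1c(Br)c(OCc3ccccc3)c2c(c1Br)O[C@H](c1ccc(OCc3ccccc3)c(OCc3ccccc3)c1)[C@H](OC(C)=O)[C@H]2c1c(O)c(Br)cc2c1O[C@H](c1ccc(OCc3ccccc3)c(OCc3ccccc3)c1)[C@H](OCc1ccccc1)[C@H]2c1c(OCc2ccccc2)c(Br)c(OCc2ccccc2)c(C=O)c1O | intermediate
26 | 2-hydroxybenzyl alcohol corresponding to 25 (5-hydroxymethyl in place of 5-formyl) | c1ccccc1COc1c(Br)c(OCc3ccccc3)c2c(c1Br)O[C@H](c1ccc(OCc3ccccc3)c(OCc3ccccc3)c1)[C@H](OC(C)=O)[C@H]2c1c(O)c(Br)cc2c1O[C@H](c1ccc(OCc3ccccc3)c(OCc3ccccc3)c1)[C@H](OCc1ccccc1)[C@H]2c1c(OCc2ccccc2)c(Br)c(OCc2ccccc2)c(CO)c1O | intermediate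
27 | (E)-2-[2-(3,4-bis(benzyloxy)phenyl)ethenyl]-4,4,5,5-tetramethyl-1,3,2-dioxaborolane | CC1(C)OB(/C=C/c2ccc(OCc3ccccc3)c(OCc3ccccc3)c2)OC1(C)C | intermediate
28 | potassium (E)-[2-(3,4-bis(benzyloxy)phenyl)ethenyl]trifluoroborate | [K+].F[B-](F)(F)/C=C/c1ccc(OCc2ccccc2)c(OCc2ccccc2)c1 | intermediate
29 | (E)-2-[3,4-bis(benzyloxy)phenyl]ethenyl acetate | CC(=O)O/C=C/c1ccc(OCc2ccccc2)c(OCc2ccccc2)c1 | intermediate
30 | ortho-quinone methide from 26 (3,5-bis(benzyloxy)-4-bromo-6-methylidenecyclohexa-2,4-dien-1-one carrying the flavanyl group at C2) | c1ccccc1COc1c(Br)c(OCc3ccccc3)c2c(c1Br)O[C@H](c1ccc(OCc3ccccc3)c(OCc3ccccc3)c1)[C@H](OC(C)=O)[C@H]2c1c(O)c(Br)cc2c1O[C@H](c1ccc(OCc3ccccc3)c(OCc3ccccc3)c1)[C@H](OCc1ccccc1)[C@H]2C1=C(OCc2ccccc2)C(Br)=C(OCc2ccccc2)C(=C)C1=O | intermediate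
31 | 3-O-acetyl-5,7,3′,4′-tetra-O-benzyl-6,8-dibromoepicatechin-(4β→8)-[3,3′,4′-tri-O-benzyl-6-bromoepifisetinidol]-(4β→8)-[3-O-acetyl-5,7,3′,4′-tetra-O-benzyl-6-bromocatechin] | c1ccccc1COc1c(Br)c(OCc3ccccc3)c2c(c1Br)O[C@H](c1ccc(OCc3ccccc3)c(OCc3ccccc3)c1)[C@H](OC(C)=O)[C@H]2c1c(O)c(Br)cc2c1O[C@H](c1ccc(OCc3ccccc3)c(OCc3ccccc3)c1)[C@H](OCc1ccccc1)[C@H]2c1c(OCc3ccccc3)c(Br)c(OCc3ccccc3)c2c1O[C@H](c1ccc(OCc3ccccc3)c(OCc3ccccc3)c1)[C@@H](OC(C)=O)C2 | intermediate
32 | 5,7,3′,4′-tetra-O-benzyl-6,8-dibromoepicatechin-(4β→8)-[3,3′,4′-tri-O-benzyl-6-bromoepifisetinidol]-(4β→8)-[5,7,3′,4′-tetra-O-benzyl-6-bromocatechin] | c1ccccc1COc1c(Br)c(OCc3ccccc3)c2c(c1Br)O[C@H](c1ccc(OCc3ccccc3)c(OCc3ccccc3)c1)[C@H](O)[C@H]2c1c(O)c(Br)cc2c1O[C@H](c1ccc(OCc3ccccc3)c(OCc3ccccc3)c1)[C@H](OCc1ccccc1)[C@H]2c1c(OCc3ccccc3)c(Br)c(OCc3ccccc3)c2c1O[C@H](c1ccc(OCc3ccccc3)c(OCc3ccccc3)c1)[C@@H](O)C2 | intermediate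
33 | epicatechin-(4β→8)-epifisetinidol-(4β→8)-catechin (CNP0270097.1) | Oc1cc(O)c2c(c1)O[C@H](c1ccc(O)c(O)c1)[C@H](O)[C@H]2c1c(O)ccc2c1O[C@H](c1ccc(O)c(O)c1)[C@H](O)[C@H]2c1c(O)cc(O)c2c1O[C@H](c1ccc(O)c(O)c1)[C@@H](O)C2 | target

## Step count and risks

Total step count: 25. Longest linear sequence: 19 steps (steps 1–14, 19, 20, 23, 24, 25).

Steps most likely to fail:

1. Step 23 (the step labelled as a proposed new method). What may go wrong: reversed regiochemistry of the cycloaddition (bond formation directed by the ester oxygen rather than the aryl group), poor facial selectivity on the dienophile relative to the six existing stereocentres, or C-alkenylation with loss of the proton instead of ring closure. Fallback (known chemistry), setting out from 26 and using 28: acid-catalysed conjugate alkenylation of the quinone methide by the trifluoroborate 28 (diphenyl phosphate, CH2Cl2) should give the (E)-2-cinnamylphenol F1. Silylation of both phenols (TBSCl, imidazole) gives the bis-silyl ether F2. Shi epoxidation with the L-fructose-derived ketone, as in step 5, gives the (S,S)-epoxide F3. TBAF/AcOH followed by CSA, as in step 6, closes ring C by 6-endo phenol opening to the 2,3-trans flavan-3-ol F4. K2CO3/MeOH removes the remaining acetate, and the route is rejoined at 32.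

2. Step 19. What may go wrong: slow capture of the capped cation at the hindered C8, which lacks a para oxygen, so that alkylation of the catechol B rings or decay of the cation competes. Fallback, setting out from 24 and using 19: mild aqueous acid converts 24 into the 4β-alcohol F5. A Mitsunobu reaction (PPh3, DIAD) joins F5 to the unhindered 7-hydroxyl of 19 as the aryl flavan-4-yl ether F6. BF3·OEt2 at low temperature then effects the O→C (Fries-type) shift of the flavanyl group within the ion pair to the only free ortho carbon, C8, giving 25, where the route is rejoined.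

3. Step 10. What may go wrong: hydride abstraction at C2 (benzylic to ring B and next to O1) or dehydrogenation to the flav-3-ene instead of clean C4 etherification, because the 5-deoxy ring A is less electron-rich than in the catechin series. Fallback, setting out from 13: Pd(PPh3)4/K2CO3/MeOH removes the allyl group to give the 7-hydroxyflavan F7. DDQ (1.1 equiv) with 2-ethoxyethanol then oxidises the para-hydroxybenzylic C4 in the phenol (quinone methide) manifold, which is far more facile than ether oxidation, to give the 4β-(2-ethoxyethoxy) phenol F8. Mitsunobu O-allylation (allyl alcohol, PPh3, DIAD) returns 14, where the route is rejoined.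

Further compounds
F1 | step 23 | (E)-2-cinnamylphenol: analogue of 26 with an (E)-3-[3,4-bis(benzyloxy)phenyl]prop-2-en-1-yl group in place of the hydroxymethyl group | c1ccccc1COc1c(Br)c(OCc3ccccc3)c2c(c1Br)O[C@H](c1ccc(OCc3ccccc3)c(OCc3ccccc3)c1)[C@H](OC(C)=O)[C@H]2c1c(O)c(Br)cc2c1O[C@H](c1ccc(OCc3ccccc3)c(OCc3ccccc3)c1)[C@H](OCc1ccccc1)[C@H]2c1c(OCc2ccccc2)c(Br)c(OCc2ccccc2)c(C/C=C/c2ccc(OCc3ccccc3)c(OCc3ccccc3)c2)c1O
F2 | step 23 | bis(tert-butyldimethylsilyl) ether of F1 (both phenols silylated) | c1ccccc1COc1c(Br)c(OCc3ccccc3)c2c(c1Br)O[C@H](c1ccc(OCc3ccccc3)c(OCc3ccccc3)c1)[C@H](OC(C)=O)[C@H]2c1c(O[Si](C)(C)C(C)(C)C)c(Br)cc2c1O[C@H](c1ccc(OCc3ccccc3)c(OCc3ccccc3)c1)[C@H](OCc1ccccc1)[C@H]2c1c(OCc2ccccc2)c(Br)c(OCc2ccccc2)c(C/C=C/c2ccc(OCc3ccccc3)c(OCc3ccccc3)c2)c1O[Si](C)(C)C(C)(C)C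
F3 | step 23 | (2S,3S)-epoxide of F2 | c1ccccc1COc1c(Br)c(OCc3ccccc3)c2c(c1Br)O[C@H](c1ccc(OCc3ccccc3)c(OCc3ccccc3)c1)[C@H](OC(C)=O)[C@H]2c1c(O[Si](C)(C)C(C)(C)C)c(Br)cc2c1O[C@H](c1ccc(OCc3ccccc3)c(OCc3ccccc3)c1)[C@H](OCc1ccccc1)[C@H]2c1c(OCc2ccccc2)c(Br)c(OCc2ccccc2)c(C[C@@H]2O[C@H]2c2ccc(OCc3ccccc3)c(OCc3ccccc3)c2)c1O[Si](C)(C)C(C)(C)C
F4 | step 23 | analogue of 31 with a free 3-hydroxyl on the lower (2R,3S) catechin unit (upper 3-O-acetyl retained) | c1ccccc1COc1c(Br)c(OCc3ccccc3)c2c(c1Br)O[C@H](c1ccc(OCc3ccccc3)c(OCc3ccccc3)c1)[C@H](OC(C)=O)[C@H]2c1c(O)c(Br)cc2c1O[C@H](c1ccc(OCc3ccccc3)c(OCc3ccccc3)c1)[C@H](OCc1ccccc1)[C@H]2c1c(OCc3ccccc3)c(Br)c(OCc3ccccc3)c2c1O[C@H](c1ccc(OCc3ccccc3)c(OCc3ccccc3)c1)[C@@H](O)C2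
F5 | step 19 | 3-O-acetyl-5,7,3′,4′-tetra-O-benzyl-6,8-dibromo-4β-hydroxyepicatechin | c1ccccc1COc1c(Br)c(OCc3ccccc3)c2c(c1Br)O[C@H](c1ccc(OCc3ccccc3)c(OCc3ccccc3)c1)[C@H](OC(C)=O)[C@H]2O
F6 | step 19 | aryl ether of F5 with the 7-hydroxyl of 19 (C4 drawn 4α after Mitsunobu inversion; this centre is lost on ionisation) | c1ccccc1COc1c(Br)c(OCc3ccccc3)c2c(c1Br)O[C@H](c1ccc(OCc3ccccc3)c(OCc3ccccc3)c1)[C@H](OC(C)=O)[C@@H]2Oc1c(Br)cc2c(c1)O[C@H](c1ccc(OCc3ccccc3)c(OCc3ccccc3)c1)[C@H](OCc1ccccc1)[C@H]2c1c(OCc2ccccc2)c(Br)c(OCc2ccccc2)c(C=O)c1O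
F7 | step 10 | (2R,3R)-3-(benzyloxy)-2-[3,4-bis(benzyloxy)phenyl]chroman-7-ol | Oc1ccc2c(c1)O[C@H](c1ccc(OCc3ccccc3)c(OCc3ccccc3)c1)[C@H](OCc1ccccc1)C2
F8 | step 10 | 4β-(2-ethoxyethoxy) derivative of F7 | Oc1ccc2c(c1)O[C@H](c1ccc(OCc3ccccc3)c(OCc3ccccc3)c1)[C@H](OCc1ccccc1)[C@H]2OCCOCC
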